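**Retrosynthetic overview**
- Endgame: C-19 is added to C-4 of a 19-nor bicyclic dione by catalytic asymmetric hydroxymethylation; the C-3 ketone comes from a nitro group (Nef).
- Ring A: C-1–C-2 and C-4–C-5 are made together by an amine-catalysed (3+3) annulation of the ring B enone with 3-nitrobut-3-en-2-yl pivalate, which supplies C-2, C-3, C-4 and C-18.
- Enabling feature: in ring B the C-6 carbonyl makes C-5 (α-CH) and the methyl on C-10 (future C-1, a γ-CH3) a vinylogous 1,3-dinucleophile, and because C-9 is quaternary this methyl is the only γ-position.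
- Ring B and C-9: enantioselective Diels–Alder reaction of tiglic aldehyde with a 2-silyloxypenta-1,3-diene; side chain by Wittig/B-alkyl Suzuki coupling; enone by Saegusa oxidation; C-7 oxygen by α′-hydroxylation, oxidised to the diosphenol last.
- Ring order: ring B (step 2), then ring A (step 13).

Key step: step 13

Remark: locants are halimane-type. Ring A is C-1, C-2, C-3 (ketone), C-4 (C-18 methyl, C-19 CH2OAc), C-5, C-10. Ring B is C-5, C-6 (ketone), C-7 (enol OH), C-8 (C-17 methyl), C-9 (C-20 methyl, chain C-11 to C-15 with C-16 on C-13), C-10. The target SMILES is read as (4S,9S,13E).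

**Step 1**
Reactants: 1 (E)-pent-3-en-2-one
Product: 2 (E)-2-(triisopropylsilyloxy)penta-1,3-diene
Conditions: LiN(iPr)2, THF, -78 °C; then iPr3SiOTf
Reagents that add atoms: triisopropylsilyl triflate, CC(C)[Si](OS(=O)(=O)C(F)(F)F)(C(C)C)C(C)C
Why: Kinetic deprotonation of the methyl group of the enone and O-silylation of the cross-conjugated enolate (silyl enol ether formation) should give the 2-silyloxydiene with the (E)-alkene unchanged.

**Step 2**
Reactants: 2 (E)-2-(triisopropylsilyloxy)penta-1,3-diene; 3 (E)-2-methylbut-2-enal (tiglic aldehyde)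
Product: 4 1,2,6-trimethyl-4-(triisopropylsilyloxy)cyclohex-3-ene-1-carbaldehyde
Conditions: (R)-3,3-diphenyl-1-(o-tolyl)tetrahydropyrrolo[1,2-c][1,3,2]oxazaborole·HNTf2 (20 mol %), CH2Cl2, -78 to -40 °C
Reagents that add atoms: none
Why: Catalytic enantioselective Diels–Alder reaction: the cationic oxazaborolidinium binds the enal and blocks one face so that the quaternary centre C-9 is set by catalyst control (catalyst antipode chosen by the usual formyl C–H···O binding model), the silyloxy group and the terminal methyl of the diene both steer its CH2 terminus to the β-carbon of the enal, and suprafacial addition to the (E)-enal places the C-8 methyl cis to the C-9 methyl, while the C-10 epimers (endo/exo) converge in step 7.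

**Step 3**
Reactants: 4 Diels–Alder aldehyde
Product: 5 4-ethenyl-3,4,5-trimethyl-1-(triisopropylsilyloxy)cyclohex-1-ene
Conditions: Ph3PCH3Br, KN(SiMe3)2, THF, 0 °C to rt
Reagents that add atoms: methyltriphenylphosphonium bromide (as its ylide), C[P+](c1ccccc1)(c1ccccc1)c1ccccc1.[Br-]
Why: Wittig methylenation of a non-enolisable neopentyl aldehyde should proceed without touching the silyl enol ether, and no stereocentre is affected.

**Step 4**
Reactants: 6 but-2-yn-1-ol
Product: 7 tert-butyl(but-2-yn-1-yloxy)dimethylsilane
Conditions: tBuMe2SiCl, imidazole, DMF, rt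
Reagents that add atoms: tert-butyldimethylsilyl chloride, CC(C)(C)[Si](C)(C)Cl
Why: Standard silylation of a primary alcohol (silyl ether formation).

**Step 5**
Reactants: 7 silyl ether of but-2-yn-1-ol
Product: 8 (E)-tert-butyl[(3-iodobut-2-en-1-yl)oxy]dimethylsilane
Conditions: Cp2Zr(H)Cl, THF, rt to 40 °C; then I2, 0 °C
Reagents that add atoms: iodine, II
Why: Hydrozirconation adds Zr–H syn across the alkyne with zirconium on the less hindered methyl-bearing carbon, and iodinolysis with retention gives the (E)-vinyl iodide (hydrozirconation–iodination).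

**Step 6**
Reactants: 5 vinyl compound; 8 (E)-vinyl iodide
Product: 10 silyl enol ether carrying the complete C-11 to C-16 side chain, via B-alkyl-9-borabicyclononane adduct 9 (not isolated)
Conditions: 9-BBN, THF, rt; then 8, Pd(dppf)Cl2 (5 mol %), AsPh3, Cs2CO3, DMF/H2O, rt
Reagents that add atoms: none
Why: 9-BBN hydroborates only the unhindered monosubstituted alkene at its terminus, and the B-alkyl Suzuki–Miyaura coupling joins C-12 to C-13 with retention of the (E)-geometry of 8.

**Step 7**
Reactants: 10 side-chain silyl enol ether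
Product: 11 4-[(3E)-5-(tert-butyldimethylsilyloxy)-3-methylpent-3-en-1-yl]-3,4,5-trimethylcyclohex-2-en-1-one
Conditions: Pd(OAc)2 (10 mol %), O2 (1 atm), DMSO, 50 °C
Reagents that add atoms: none
Why: Saegusa–Ito oxidation: the palladium enolate formed at C-5 has its only β-hydrogen on C-10, so β-hydride elimination gives the C-5=C-10 enone and removes the C-10 stereocentre.

**Step 8**
Reactants: 11 ring B enone
Product: 12 6-hydroxy derivative of 11 (hydroxyl on C-7 of the target numbering)
Conditions: LiN(iPr)2, THF, -78 °C; then 2-(phenylsulfonyl)-3-phenyloxaziridine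
Reagents that add atoms: 2-(phenylsulfonyl)-3-phenyloxaziridine, O=S(=O)(c1ccccc1)N1OC1c1ccccc1
Why: Kinetic deprotonation of a cyclohexenone by a lithium amide occurs at the α′-carbon (C-7) and the cross-conjugated enolate is hydroxylated by the N-sulfonyloxaziridine (enolate hydroxylation); the C-7 configuration does not matter because C-7 becomes sp2 in step 18.

**Step 9**
Reactants: 12 α′-hydroxy enone
Product: 13 6-(tert-butyldimethylsilyloxy) derivative of 11
Conditions: tBuMe2SiOTf, 2,6-lutidine, CH2Cl2, -78 °C
Reagents that add atoms: tert-butyldimethylsilyl triflate, CC(C)(C)[Si](C)(C)OS(=O)(=O)C(F)(F)F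
Why: Silylation of the secondary alcohol protects the ketol against amines, bases and the later acetylation (silyl ether formation).

**Step 10**
Reactants: 14 2-nitroethanol; 15 acetaldehyde
Product: 16 2-nitrobutane-1,3-diol
Conditions: KOtBu (5 mol %), THF/tBuOH, 0 °C
Reagents that add atoms: none
Why: Henry (nitroaldol) reaction of the nitronate of 14 with the aldehyde; the mixture of diastereomers is of no consequence.

**Step 11**
Reactants: 16 2-nitrobutane-1,3-diol
Product: 18 3-nitrobut-3-en-2-ol, via primary mesylate 17 (not isolated)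
Conditions: MeSO2Cl (1.05 equiv), Et3N (2.1 equiv), CH2Cl2, -40 to 0 °C
Reagents that add atoms: none
Why: The primary hydroxyl is sulfonylated faster than the secondary one and the β-mesyloxy nitro compound loses methanesulfonate by E1cB elimination through its nitronate, which fixes the alkene at the terminal position (nitroaldol dehydration).

**Step 12**
Reactants: 18 3-nitrobut-3-en-2-ol
Product: 19 3-nitrobut-3-en-2-yl 2,2-dimethylpropanoate
Conditions: (tBuCO)2O, Sc(OTf)3 (1 mol %), CH2Cl2, 0 °C
Reagents that add atoms: pivalic anhydride, CC(C)(C)C(=O)OC(=O)C(C)(C)C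
Why: Lewis-acid-catalysed acylation of the secondary alcohol avoids the amine bases that would add to the nitroalkene (esterification).

**Step 13**
Reactants: 13 silylated ring B enone; 19 3-nitrobut-3-en-2-yl pivalate
Product: 22 3-nitro-7,15-bis(tert-butyldimethylsilyloxy)-19-norhalima-5(10),13E-dien-6-one, via open-chain nitroalkene 20 (not isolated), via deconjugated enone 21 (not isolated)
Conditions: 9-amino-9-deoxy-epi-quinine (20 mol %), PhCO2H (20 mol %), toluene, 40 °C
Reagents that add atoms: none
Why: Proposed new method: the amine condenses with the C-6 ketone, γ-deprotonation at the C-10 methyl gives an extended dienamine whose exocyclic carbon (C-1) adds to the CH2 terminus of 19 (vinylogous Michael addition), the nitronate expels pivalate (E1cB) to give nitroalkene 20, and the re-formed dienamine closes ring A through its α-carbon (C-5) by intramolecular Michael addition onto C-4, after which hydrolysis and conjugation (21 to 22) release the catalyst. The closest known reaction types are the (3+3) annulation of enamines with 2-nitroallyl esters and the amine-catalysed vinylogous Michael addition of β-methylcyclohexenones to nitroalkenes; the α,γ-mode on a cyclohexenone is new. Ring A is the only ring closed, in a 6-endo-trig conjugate addition in which both carbons of the nitroalkene become ring atoms. The new centres at C-3 and C-4 and the transient one at C-5 need no control, because C-5 returns to sp2, C-3 becomes the ketone in step 14 and C-4 is set afresh under catalyst control in step 15. The step needs γ-then-α site selectivity and one orientation of the three-carbon unit: C-9 is quaternary so the C-10 methyl is the only γ-position, an enamine toward C-7 cannot close a six-membered ring, and 19 has a single Michael terminus (its CH2) with the leaving group on the methyl-bearing carbon, so C-2 must bond to C-1 and C-4 to C-5. N-(2-Nitroallyl) adducts of the amine are themselves allyl-transfer reagents, so alkylation of the catalyst should be reversible.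

**Step 14**
Reactants: 22 nitro-bicyclic enone
Product: 23 7,15-bis(tert-butyldimethylsilyloxy)-19-norhalima-5(10),13E-diene-3,6-dione
Conditions: NaOMe, MeOH, 0 °C; then TiCl3 (aq. HCl), NH4OAc, H2O/MeOH, rt
Reagents that add atoms: water, O
Why: Nef reaction in its reductive titanium variant: the nitronate is reduced to the N–H imine, which hydrolyses to the C-3 ketone under buffered conditions that the silyl ethers, the enone and the trisubstituted alkene should survive.

**Step 15**
Reactants: 23 bicyclic 3,6-dione
Product: 25 19-hydroxy-7,15-bis(tert-butyldimethylsilyloxy)halima-5(10),13E-diene-3,6-dione, via trimethylsilyl enol ether 24 (not isolated)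
Conditions: KN(SiMe3)2 (1.0 equiv), THF, -78 to -20 °C; Me3SiCl; then Sc(OTf)3 (10 mol %), enantiopure C2-symmetric 6,6′-bis(1-hydroxy-2,2-dimethylpropyl)-2,2′-bipyridine (12 mol %), aq. HCHO, DME, -20 °C
Reagents that add atoms: formaldehyde, C=O
Why: The C-4 hydrogen is the most acidic one (α to the C-3 ketone and allylic to C-5=C-10), so equilibrating deprotonation and O-silylation give a single enol ether, and the Sc(OTf)3–chiral bipyridine-catalysed Mukaiyama aldol reaction with aqueous formaldehyde adds C-19 to one face of it, so that the quaternary centre C-4 is set by catalyst control (ligand antipode chosen for 4S; the remote C-9 centre gives no bias either way).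

**Step 16**
Reactants: 25 19-hydroxy dione
Product: 26 19-acetoxy-7,15-bis(tert-butyldimethylsilyloxy)halima-5(10),13E-diene-3,6-dione
Conditions: Ac2O, pyridine, DMAP (cat.), CH2Cl2, 0 °C
Reagents that add atoms: acetic anhydride, CC(=O)OC(C)=O
Why: Acylation of the neopentyl primary alcohol (esterification); the only other hydroxyls are silylated.

**Step 17**
Reactants: 26 bis-silyl acetate
Product: 27 19-acetoxy-7,15-dihydroxyhalima-5(10),13E-diene-3,6-dione
Conditions: HF·pyridine, pyridine, THF, 0 °C to rt
Reagents that add atoms: none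
Why: Fluoride-mediated desilylation removes both silyl ethers, while the acetate and the non-enolisable C-4 centre are stable to the buffered reagent.

**Step 18**
Reactants: 27 α-hydroxy ketone
Product: 29 (4S,9S,13E)-19-acetoxy-7,15-dihydroxyhalima-5(10),7,13-triene-3,6-dione (target), via 6,7-diketone tautomer 28 (not isolated)
Conditions: Cu(OAc)2·H2O (2.2 equiv), MeOH, rt
Reagents that add atoms: none
Why: Cu(OAc)2 oxidises α-hydroxy ketones to 1,2-diketones through the copper enediolate and leaves the primary allylic alcohol alone (acyloin oxidation), and the diketone can enolise only toward C-8, which gives the diosphenol of the target and removes the C-7 and C-8 stereocentres.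

**Compound list**
1 | (E)-pent-3-en-2-one | C/C=C/C(C)=O | starting material
2 | (E)-2-(triisopropylsilyloxy)penta-1,3-diene | C/C=C/C(=C)O[Si](C(C)C)(C(C)C)C(C)C | intermediate
3 | (E)-2-methylbut-2-enal (tiglic aldehyde) | C/C=C(\C)C=O | starting material
4 | 1,2,6-trimethyl-4-(triisopropylsilyloxy)cyclohex-3-ene-1-carbaldehyde; C-1 (= C-9) configured as in the target, 6-methyl (C-17) cis to 1-methyl (C-20), C-2 (= C-10) epimer mixture | CC1C=C(O[Si](C(C)C)(C(C)C)C(C)C)C[C@H](C)[C@@]1(C)C=O | intermediate
5 | 4-ethenyl-3,4,5-trimethyl-1-(triisopropylsilyloxy)cyclohex-1-ene, stereochemistry as in 4 | CC1C=C(O[Si](C(C)C)(C(C)C)C(C)C)C[C@H](C)[C@@]1(C)C=C | intermediate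
6 | but-2-yn-1-ol | CC#CCO | starting material
7 | tert-butyl(but-2-yn-1-yloxy)dimethylsilane | CC#CCO[Si](C)(C)C(C)(C)C | intermediate
8 | (E)-tert-butyl[(3-iodobut-2-en-1-yl)oxy]dimethylsilane | I/C(C)=C/CO[Si](C)(C)C(C)(C)C | intermediate
9 | B-alkyl-9-borabicyclo[3.3.1]nonane from hydroboration of 5 | CC1C=C(O[Si](C(C)C)(C(C)C)C(C)C)C[C@H](C)[C@@]1(C)CCB1C2CCCC1CCC2 | intermediate
10 | 4-[(3E)-5-(tert-butyldimethylsilyloxy)-3-methylpent-3-en-1-yl]-3,4,5-trimethyl-1-(triisopropylsilyloxy)cyclohex-1-ene, stereochemistry as in 4 | CC1C=C(O[Si](C(C)C)(C(C)C)C(C)C)C[C@H](C)[C@@]1(C)CC/C(C)=C/CO[Si](C)(C)C(C)(C)C | intermediate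
11 | 4-[(3E)-5-(tert-butyldimethylsilyloxy)-3-methylpent-3-en-1-yl]-3,4,5-trimethylcyclohex-2-en-1-one; C-4 (= C-9) as in the target, 4- and 5-methyls cis | CC1=CC(=O)C[C@H](C)[C@@]1(C)CC/C(C)=C/CO[Si](C)(C)C(C)(C)C | intermediate
12 | 6-hydroxy derivative of 11 (OH on C-7 of the target numbering, epimer mixture) | CC1=CC(=O)C(O)[C@H](C)[C@@]1(C)CC/C(C)=C/CO[Si](C)(C)C(C)(C)C | intermediate
13 | 6-(tert-butyldimethylsilyloxy) derivative of 11 (C-7 epimer mixture) | CC1=CC(=O)C(O[Si](C)(C)C(C)(C)C)[C@H](C)[C@@]1(C)CC/C(C)=C/CO[Si](C)(C)C(C)(C)C | intermediate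
14 | 2-nitroethanol | OCC[N+](=O)[O-] | starting material
15 | acetaldehyde | CC=O | starting material
16 | 2-nitrobutane-1,3-diol (diastereomer mixture) | CC(O)C(CO)[N+](=O)[O-] | intermediate
17 | 3-hydroxy-2-nitrobutyl methanesulfonate | CC(O)C(COS(C)(=O)=O)[N+](=O)[O-] | intermediate
18 | 3-nitrobut-3-en-2-ol (racemic) | C=C(C(C)O)[N+](=O)[O-] | intermediate
19 | 3-nitrobut-3-en-2-yl 2,2-dimethylpropanoate (racemic) | C=C(C(C)OC(=O)C(C)(C)C)[N+](=O)[O-] | intermediate
20 | enone 13 carrying a (3E)-3-nitropent-3-en-1-yl chain on C-10 in place of the methyl | C/C=C(\CCC1=CC(=O)C(O[Si](C)(C)C(C)(C)C)[C@H](C)[C@@]1(C)CC/C(C)=C/CO[Si](C)(C)C(C)(C)C)[N+](=O)[O-] | intermediate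
21 | ring-closed nitro ketone with the alkene at C-1=C-10 and hydrogen on C-5 (C-3, C-4, C-5, C-7 unassigned) | CC1C([N+](=O)[O-])CC=C2C1C(=O)C(O[Si](C)(C)C(C)(C)C)[C@H](C)[C@@]2(C)CC/C(C)=C/CO[Si](C)(C)C(C)(C)C | intermediate
22 | 3-nitro-7,15-bis(tert-butyldimethylsilyloxy)-19-norhalima-5(10),13E-dien-6-one; C-9 as in the target, 8-methyl cis to 9-methyl, C-3, C-4 and C-7 epimer mixtures | CC1C([N+](=O)[O-])CCC2=C1C(=O)C(O[Si](C)(C)C(C)(C)C)[C@H](C)[C@@]2(C)CC/C(C)=C/CO[Si](C)(C)C(C)(C)C | intermediate
23 | 7,15-bis(tert-butyldimethylsilyloxy)-19-norhalima-5(10),13E-diene-3,6-dione (C-4 and C-7 epimer mixtures) | CC1C(=O)CCC2=C1C(=O)C(O[Si](C)(C)C(C)(C)C)[C@H](C)[C@@]2(C)CC/C(C)=C/CO[Si](C)(C)C(C)(C)C | intermediate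
24 | 3-(trimethylsilyloxy)-3,5(10)-diene (enol ether of 23 toward C-4) | CC1=C(O[Si](C)(C)C)CCC2=C1C(=O)C(O[Si](C)(C)C(C)(C)C)[C@H](C)[C@@]2(C)CC/C(C)=C/CO[Si](C)(C)C(C)(C)C | intermediate
25 | 19-hydroxy-7,15-bis(tert-butyldimethylsilyloxy)halima-5(10),13E-diene-3,6-dione; C-4 and C-9 as in the target | OC[C@@]1(C)C(=O)CCC2=C1C(=O)C(O[Si](C)(C)C(C)(C)C)[C@H](C)[C@@]2(C)CC/C(C)=C/CO[Si](C)(C)C(C)(C)C | intermediate
26 | 19-acetoxy-7,15-bis(tert-butyldimethylsilyloxy)halima-5(10),13E-diene-3,6-dione | CC(=O)OC[C@@]1(C)C(=O)CCC2=C1C(=O)C(O[Si](C)(C)C(C)(C)C)[C@H](C)[C@@]2(C)CC/C(C)=C/CO[Si](C)(C)C(C)(C)C | intermediate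
27 | 19-acetoxy-7,15-dihydroxyhalima-5(10),13E-diene-3,6-dione | CC(=O)OC[C@@]1(C)C(=O)CCC2=C1C(=O)C(O)[C@H](C)[C@@]2(C)CC/C(C)=C/CO | intermediate
28 | 19-acetoxy-15-hydroxyhalima-5(10),13E-diene-3,6,7-trione | CC(=O)OC[C@@]1(C)C(=O)CCC2=C1C(=O)C(=O)[C@H](C)[C@@]2(C)CC/C(C)=C/CO | intermediate
29 | (4S,9S,13E)-19-acetoxy-7,15-dihydroxyhalima-5(10),7,13-triene-3,6-dione | CC(=O)OC[C@@]1(C)C(=O)CCC2=C1C(=O)C(O)=C(C)[C@@]2(C)CC/C(C)=C/CO | target

**Step count**
Total step count: 18. Longest linear sequence: 13 steps (1, 2, 3, 6, 7, 8, 9, 13, 14, 15, 16, 17, 18).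

**Steps most likely to fail**

Step 13. The cascade may stall or go astray: the amine may be consumed by the nitroalkene, the nitroalkene may polymerise, the first addition may go through the α-carbon, or the ring-closing conjugate addition at the congested C-5 may not occur. The fallback sets out from 13 and returns at 22, building ring A stepwise with known reactions. Amine-catalysed vinylogous Michael addition of 13 to freshly prepared nitroethylene (same primary amine and acid) should give the 3-(3-nitropropyl)cyclohexenone F1. A Henry reaction of F1 with acetaldehyde (cat. KOtBu) should give the β-nitro alcohol F2. Dehydration (MeSO2Cl, Et3N) then gives nitroalkene 20 as an isolated compound, and DBU in MeCN should close ring A by intramolecular Michael addition of the extended enolate through C-5 and conjugate the alkene to give 22.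

Step 2. The trisubstituted enal may be too unreactive toward a terminally substituted diene, so that open-chain Mukaiyama–Michael addition or poor facial selectivity takes over. The fallback sets out from 2 and 3 and returns at 4. The cycloaddition is run without asymmetric induction (toluene, 110 °C, sealed tube, or Me2AlCl, CH2Cl2, -78 °C) to give the racemic aldehyde F3, which is resolved by preparative chromatography on a chiral stationary phase; the enantiomer with the target C-9 configuration is 4.

Step 15. Facial selectivity at the tetrasubstituted enol ether may be poor (erosion of the C-4 configuration), the silyl group may be lost before C–C bond formation, or formaldehyde may be lost again by retro-aldol reaction. The fallback sets out from 23 and returns at 26. Non-selective hydroxymethylation (KN(SiMe3)2, THF; then monomeric formaldehyde) gives the C-4 epimer mixture F4. Lipase-catalysed acylation with vinyl acetate (Burkholderia cepacia lipase, to be screened) then differentiates the two epimeric neopentyl alcohols. The 4S material is collected either directly as acetate 26 or, if the enzyme prefers the other epimer, as residual alcohol 25, which is acetylated as in step 16. The unwanted 4-epi alcohol F5 (after methanolysis if it was the acetylated epimer) is returned to 23 by retro-aldol loss of formaldehyde (K2CO3, MeOH).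

Further compounds
F1 | step 13 | 6-(tert-butyldimethylsilyloxy)-4-[(3E)-5-(tert-butyldimethylsilyloxy)-3-methylpent-3-en-1-yl]-4,5-dimethyl-3-(3-nitropropyl)cyclohex-2-en-1-one | O=[N+]([O-])CCCC1=CC(=O)C(O[Si](C)(C)C(C)(C)C)[C@H](C)[C@@]1(C)CC/C(C)=C/CO[Si](C)(C)C(C)(C)C
F2 | step 13 | Henry adduct of F1 with acetaldehyde (3-(4-hydroxy-3-nitropentyl) enone, diastereomer mixture) | CC(O)C(CCC1=CC(=O)C(O[Si](C)(C)C(C)(C)C)[C@H](C)[C@@]1(C)CC/C(C)=C/CO[Si](C)(C)C(C)(C)C)[N+](=O)[O-]
F3 | step 2 | racemic 1,2,6-trimethyl-4-(triisopropylsilyloxy)cyclohex-3-ene-1-carbaldehyde (1,6-cis-dimethyl) | CC1C=C(O[Si](C(C)C)(C(C)C)C(C)C)CC(C)C1(C)C=O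
F4 | step 15 | C-4 epimer mixture of 19-hydroxy-7,15-bis(tert-butyldimethylsilyloxy)halima-5(10),13E-diene-3,6-dione | OCC1(C)C(=O)CCC2=C1C(=O)C(O[Si](C)(C)C(C)(C)C)[C@H](C)[C@@]2(C)CC/C(C)=C/CO[Si](C)(C)C(C)(C)C
F5 | step 15 | 4-epi-25 (4R alcohol) | OC[C@]1(C)C(=O)CCC2=C1C(=O)C(O[Si](C)(C)C(C)(C)C)[C@H](C)[C@@]2(C)CC/C(C)=C/CO[Si](C)(C)C(C)(C)C
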